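**Retrosynthetic overview**
1. C40 = C15 + C10 + C15: two Wittig bonds (C11=C12 and C11'=C12') join the trans (5S,6S) and the cis (5'R,6'S) C15 phosphonium salts, both with C3 masked as a dioxolane, to commercial C10 dialdehyde; the ketals come off last.
2. Each C15 salt ← C13 methyl enone (HWE, reduction, bromide/PPh3) ← (E)-δ-hydroxy enoate that already carries the C5/C6 stereodiad.
3. Both hydroxy enoates ← 5,6-epoxy enoates by palladium/formate hydrogenolysis: E-olefin gives hydride with inversion at C6 (cis), Z-olefin gives net retention (trans). The two epoxides are enantiomers from Sharpless epoxidation (D- or L-tartrate) of one achiral allylic alcohol.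
4. Key C–C bond: C1–C6 of the ring, made by intermolecular Michael addition of ethyl acetoacetate to mesityl oxide with aldol ring closure in the same flask; ketalisation (with double-bond shift) and reduction then give the allylic alcohol.
5. Ring order: carbocycle first (step 1), dioxolane second (step 2), oxirane third (steps 4 and 13, opened in steps 7 and 16); dioxolanes are removed in the final step.

Assumption: ring atoms are referred to by carotenoid numbering (C1 gem-dimethyl, C3 carbonyl, C5 carbinol, C6 chain-bearing CH, C7 first chain carbon); the target is the all-E (5S,6S,5'R,6'S) isomer, with 5-OH trans to the chain at the unprimed end and cis at the primed end.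

**Common ring precursor**

Step 1
Reactants: 1 ethyl acetoacetate; 2 mesityl oxide (4-methylpent-3-en-2-one)
Product: 5 racemic ethyl 2,6,6-trimethyl-4-oxocyclohex-2-ene-1-carboxylate, via Michael adduct 3 (not isolated), via cyclic ketol 4 (not isolated)
Conditions: ZnCl2 (anhydrous, 0.3 equiv), toluene/heptane, reflux, Dean–Stark
Reagents that add atoms: none
Why: A ZnCl2-promoted intermolecular Michael addition of the acetoacetate enol to the β-carbon of mesityl oxide forges the congested C1–C6 bond, and the 1,5-diketone then closes by intramolecular aldol condensation to the conjugated cyclohexenone (Robinson-type annulation); the stereocentre is racemic and is erased in step 2.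

Step 2
Reactants: 5 racemic ethyl 2,6,6-trimethyl-4-oxocyclohex-2-ene-1-carboxylate
Product: 6 ethyl 7,9,9-trimethyl-1,4-dioxaspiro[4.5]dec-7-ene-8-carboxylate
Conditions: HOCH2CH2OH (2 equiv), p-TsOH·H2O (5 mol%), toluene, reflux, Dean–Stark
Reagents that add atoms: ethylene glycol OCCO
Why: Acid-catalysed ketalisation runs through the dienol ether and reprotonation leaves the C=C β,γ to the ketal, here tetrasubstituted and conjugated with the ester, which is the thermodynamic isomer (deconjugative ketalisation).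

Step 3
Reactants: 6 ethyl 7,9,9-trimethyl-1,4-dioxaspiro[4.5]dec-7-ene-8-carboxylate
Product: 7 (7,9,9-trimethyl-1,4-dioxaspiro[4.5]dec-7-en-8-yl)methanol
Conditions: LiAlH4, Et2O, 0 °C → rt; Fieser work-up
Reagents that add atoms: none
Why: LiAlH4 reduces the hindered conjugated ester by 1,2-hydride addition to the primary allylic alcohol while the dioxolane is inert (hydride ester reduction).

**Cis end group (5R,6S)**

Step 4
Reactants: 7 (7,9,9-trimethyl-1,4-dioxaspiro[4.5]dec-7-en-8-yl)methanol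
Product: 8 [(1R,6R)-2,2,6-trimethylspiro[7-oxabicyclo[4.1.0]heptane-4,2'-[1,3]dioxolan]-1-yl]methanol (5R,6R in carotenoid numbering)
Conditions: Ti(OiPr)4 (10 mol%), D-(−)-diethyl tartrate (12 mol%), t-BuOOH (2 equiv, anhydrous in decane), 4 Å MS, CH2Cl2, −20 °C
Reagents that add atoms: tert-butyl hydroperoxide CC(C)(C)OO
Why: Sharpless asymmetric epoxidation, in which the titanium–(S,S)-tartrate–alkoxide complex delivers the peroxide oxygen to one enantiotopic face of the tetrasubstituted allylic alcohol (the face opposite to that used by the L-tartrate, which gives 2S epoxides from simple allylic alcohols), setting C5 and C6 together as 5R,6R.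

Step 5
Reactants: 8 [(1R,6R)-2,2,6-trimethylspiro[7-oxabicyclo[4.1.0]heptane-4,2'-[1,3]dioxolan]-1-yl]methanol
Product: 9 (1S,6R)-2,2,6-trimethylspiro[7-oxabicyclo[4.1.0]heptane-4,2'-[1,3]dioxolane]-1-carbaldehyde
Conditions: (n-Pr)4N[RuO4] (5 mol%), N-methylmorpholine N-oxide (1.5 equiv), 4 Å MS, CH2Cl2, rt
Reagents that add atoms: none
Why: Ley–Griffith oxidation stops at the non-enolisable α-epoxy aldehyde under neutral conditions, so oxirane, ketal and both stereocentres are untouched (the descriptor at C6 changes only through CIP priorities).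

Step 6
Reactants: 9 (1S,6R)-2,2,6-trimethylspiro[7-oxabicyclo[4.1.0]heptane-4,2'-[1,3]dioxolane]-1-carbaldehyde; 10 methyl (triphenylphosphoranylidene)acetate
Product: 11 methyl (2E)-3-[(1S,6R)-2,2,6-trimethylspiro[7-oxabicyclo[4.1.0]heptane-4,2'-[1,3]dioxolan]-1-yl]prop-2-enoate
Conditions: toluene, 80 °C
Reagents that add atoms: none
Why: Wittig olefination with a stabilised ylide is E-selective and tolerates the hindered non-enolisable epoxy aldehyde, leaving the epoxide stereocentres alone.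

Step 7
Reactants: 11 methyl (2E)-3-[(1S,6R)-2,2,6-trimethylspiro[7-oxabicyclo[4.1.0]heptane-4,2'-[1,3]dioxolan]-1-yl]prop-2-enoate
Product: 12 methyl (2E)-3-[(7R,8S)-7-hydroxy-7,9,9-trimethyl-1,4-dioxaspiro[4.5]decan-8-yl]prop-2-enoate (5R,6S)
Conditions: Pd2(dba)3·CHCl3 (2.5 mol%), n-Bu3P (10 mol%), HCO2H (5 equiv), Et3N (2 equiv), 1,4-dioxane, rt
Reagents that add atoms: none
Why: Tsuji–Shimizu hydrogenolysis of an alkenyl oxirane, in which zerovalent palladium ionises the allylic C6–O bond with inversion, the syn π-allyl complex from the E-enoate keeps its face, and the formate-derived hydride passes from palladium to C6, so H enters anti to the C5 oxygen and the chain ends cis to the retained 5R hydroxyl (6S).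

Step 8
Reactants: 12 methyl (2E)-3-[(7R,8S)-7-hydroxy-7,9,9-trimethyl-1,4-dioxaspiro[4.5]decan-8-yl]prop-2-enoate
Product: 13 (2E)-3-[(7R,8S)-7-hydroxy-7,9,9-trimethyl-1,4-dioxaspiro[4.5]decan-8-yl]-N-methoxy-N-methylprop-2-enamide
Conditions: MeNH(OMe)·HCl (3 equiv), i-PrMgCl (7 equiv), THF, −20 → 0 °C
Reagents that add atoms: N,O-dimethylhydroxylamine hydrochloride CNOC.Cl
Why: Weinreb amide formation by aminolysis of the methyl ester with the chloromagnesium amide made in the flask, the extra Grignard reagent only deprotonating the tertiary alcohol.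

Step 9
Reactants: 13 (2E)-3-[(7R,8S)-7-hydroxy-7,9,9-trimethyl-1,4-dioxaspiro[4.5]decan-8-yl]-N-methoxy-N-methylprop-2-enamide
Product: 14 (3E)-4-[(7R,8S)-7-hydroxy-7,9,9-trimethyl-1,4-dioxaspiro[4.5]decan-8-yl]but-3-en-2-one
Conditions: MeMgBr (3 equiv), THF, 0 °C; cold aq. NH4Cl
Reagents that add atoms: methylmagnesium bromide C[Mg]Br
Why: Weinreb ketone synthesis, in which the stable magnesium chelate of the tetrahedral adduct prevents over-addition and the methyl enone is released only on work-up.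

Step 10
Reactants: 14 (3E)-4-[(7R,8S)-7-hydroxy-7,9,9-trimethyl-1,4-dioxaspiro[4.5]decan-8-yl]but-3-en-2-one; 15 triethyl phosphonoacetate
Product: 16 ethyl (2E,4E)-5-[(7R,8S)-7-hydroxy-7,9,9-trimethyl-1,4-dioxaspiro[4.5]decan-8-yl]-3-methylpenta-2,4-dienoate
Conditions: NaH (1.3 equiv, phosphonate anion preformed from 1.4 equiv 15), THF, 0 → 40 °C
Reagents that add atoms: none
Why: Horner–Wadsworth–Emmons olefination of the methyl ketone gives the 2E dienoate as the major isomer (about 6:1, 2Z removed by chromatography), and the weakly basic phosphonate anion leaves C6–H and the tertiary OH alone.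

Step 11
Reactants: 16 ethyl (2E,4E)-5-[(7R,8S)-7-hydroxy-7,9,9-trimethyl-1,4-dioxaspiro[4.5]decan-8-yl]-3-methylpenta-2,4-dienoate
Product: 17 (7R,8S)-8-[(1E,3E)-5-hydroxy-3-methylpenta-1,3-dien-1-yl]-7,9,9-trimethyl-1,4-dioxaspiro[4.5]decan-7-ol
Conditions: i-Bu2AlH (3.3 equiv), CH2Cl2, −78 °C; Rochelle salt
Reagents that add atoms: none
Why: i-Bu2AlH gives clean 1,2-reduction of the dienoate to the primary allylic alcohol without conjugate reduction (hydride ester reduction).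

Step 12
Reactants: 17 (7R,8S)-8-[(1E,3E)-5-hydroxy-3-methylpenta-1,3-dien-1-yl]-7,9,9-trimethyl-1,4-dioxaspiro[4.5]decan-7-ol
Product: 19 {(2E,4E)-5-[(7R,8S)-7-hydroxy-7,9,9-trimethyl-1,4-dioxaspiro[4.5]decan-8-yl]-3-methylpenta-2,4-dien-1-yl}triphenylphosphonium bromide, via allylic bromide 18 (not isolated)
Conditions: CBr4 (1.2 equiv), PPh3 (1.2 equiv), CH2Cl2, −20 → 0 °C; then PPh3 (1.5 equiv), rt; precipitate with Et2O
Reagents that add atoms: carbon tetrabromide BrC(Br)(Br)Br; triphenylphosphine c1ccccc1P(c1ccccc1)c1ccccc1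
Why: Appel bromination converts only the primary allylic alcohol (SN2, neutral, so tertiary OH and ketal survive) and the labile bromide is quaternised at once by PPh3 (SN2) to the Wittig salt.

**Trans end group (5S,6S)**

Step 13
Reactants: 7 (7,9,9-trimethyl-1,4-dioxaspiro[4.5]dec-7-en-8-yl)methanol
Product: 20 [(1S,6S)-2,2,6-trimethylspiro[7-oxabicyclo[4.1.0]heptane-4,2'-[1,3]dioxolan]-1-yl]methanol (5S,6S in carotenoid numbering)
Conditions: Ti(OiPr)4 (10 mol%), L-(+)-diethyl tartrate (12 mol%), t-BuOOH (2 equiv, anhydrous in decane), 4 Å MS, CH2Cl2, −20 °C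
Reagents that add atoms: tert-butyl hydroperoxide CC(C)(C)OO
Why: Sharpless asymmetric epoxidation with the enantiomeric (R,R)-tartrate delivers oxygen to the opposite face and sets C5 and C6 as 5S,6S.

Step 14
Reactants: 20 [(1S,6S)-2,2,6-trimethylspiro[7-oxabicyclo[4.1.0]heptane-4,2'-[1,3]dioxolan]-1-yl]methanol
Product: 21 (1R,6S)-2,2,6-trimethylspiro[7-oxabicyclo[4.1.0]heptane-4,2'-[1,3]dioxolane]-1-carbaldehyde
Conditions: (n-Pr)4N[RuO4] (5 mol%), N-methylmorpholine N-oxide (1.5 equiv), 4 Å MS, CH2Cl2, rt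
Reagents that add atoms: none
Why: Ley–Griffith oxidation to the non-enolisable epoxy aldehyde under neutral conditions, with no stereocentre at risk.

Step 15
Reactants: 21 (1R,6S)-2,2,6-trimethylspiro[7-oxabicyclo[4.1.0]heptane-4,2'-[1,3]dioxolane]-1-carbaldehyde; 22 methyl 2-[bis(2,2,2-trifluoroethoxy)phosphoryl]acetate
Product: 23 methyl (2Z)-3-[(1R,6S)-2,2,6-trimethylspiro[7-oxabicyclo[4.1.0]heptane-4,2'-[1,3]dioxolan]-1-yl]prop-2-enoate
Conditions: KN(SiMe3)2 (1.1 equiv), 18-crown-6 (3 equiv), THF, −78 → −40 °C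
Reagents that add atoms: none
Why: Still–Gennari variant of the Horner–Wadsworth–Emmons reaction, in which the electron-poor trifluoroethyl phosphonate eliminates under kinetic control to give the Z-enoate that the next step needs.

Step 16
Reactants: 23 methyl (2Z)-3-[(1R,6S)-2,2,6-trimethylspiro[7-oxabicyclo[4.1.0]heptane-4,2'-[1,3]dioxolan]-1-yl]prop-2-enoate
Product: 24 methyl (2E)-3-[(7S,8S)-7-hydroxy-7,9,9-trimethyl-1,4-dioxaspiro[4.5]decan-8-yl]prop-2-enoate (5S,6S)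
Conditions: Pd2(dba)3·CHCl3 (2.5 mol%), n-Bu3P (10 mol%), HCO2H (5 equiv), Et3N (2 equiv), 1,4-dioxane, rt
Reagents that add atoms: none
Why: Same Tsuji–Shimizu hydrogenolysis, but the anti π-allyl complex from the Z-enoate relaxes through the carbon-bound palladium ester enolate (η1 at C8, rotation about C7–C8) to the syn complex on the opposite face before hydride transfer, so hydride enters C6 syn to the C5 oxygen (net retention) and the chain ends trans to the retained 5S hydroxyl (6S), as the E-enoate.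

Step 17
Reactants: 24 methyl (2E)-3-[(7S,8S)-7-hydroxy-7,9,9-trimethyl-1,4-dioxaspiro[4.5]decan-8-yl]prop-2-enoate
Product: 25 (2E)-3-[(7S,8S)-7-hydroxy-7,9,9-trimethyl-1,4-dioxaspiro[4.5]decan-8-yl]-N-methoxy-N-methylprop-2-enamide
Conditions: MeNH(OMe)·HCl (3 equiv), i-PrMgCl (7 equiv), THF, −20 → 0 °C
Reagents that add atoms: N,O-dimethylhydroxylamine hydrochloride CNOC.Cl
Why: Weinreb amide formation by aminolysis of the methyl ester with the chloromagnesium amide, the tertiary alkoxide being a spectator.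

Step 18
Reactants: 25 (2E)-3-[(7S,8S)-7-hydroxy-7,9,9-trimethyl-1,4-dioxaspiro[4.5]decan-8-yl]-N-methoxy-N-methylprop-2-enamide
Product: 26 (3E)-4-[(7S,8S)-7-hydroxy-7,9,9-trimethyl-1,4-dioxaspiro[4.5]decan-8-yl]but-3-en-2-one
Conditions: MeMgBr (3 equiv), THF, 0 °C; cold aq. NH4Cl
Reagents that add atoms: methylmagnesium bromide C[Mg]Br
Why: Weinreb ketone synthesis through the chelated tetrahedral adduct gives the methyl enone without over-addition.

Step 19
Reactants: 26 (3E)-4-[(7S,8S)-7-hydroxy-7,9,9-trimethyl-1,4-dioxaspiro[4.5]decan-8-yl]but-3-en-2-one; 15 triethyl phosphonoacetate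
Product: 27 ethyl (2E,4E)-5-[(7S,8S)-7-hydroxy-7,9,9-trimethyl-1,4-dioxaspiro[4.5]decan-8-yl]-3-methylpenta-2,4-dienoate
Conditions: NaH (1.3 equiv, phosphonate anion preformed from 1.4 equiv 15), THF, 0 → 40 °C
Reagents that add atoms: none
Why: Horner–Wadsworth–Emmons olefination gives mainly the 2E dienoate, the minor 2Z isomer being removed by chromatography.

Step 20
Reactants: 27 ethyl (2E,4E)-5-[(7S,8S)-7-hydroxy-7,9,9-trimethyl-1,4-dioxaspiro[4.5]decan-8-yl]-3-methylpenta-2,4-dienoate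
Product: 28 (7S,8S)-8-[(1E,3E)-5-hydroxy-3-methylpenta-1,3-dien-1-yl]-7,9,9-trimethyl-1,4-dioxaspiro[4.5]decan-7-ol
Conditions: i-Bu2AlH (3.3 equiv), CH2Cl2, −78 °C; Rochelle salt
Reagents that add atoms: none
Why: i-Bu2AlH reduces the dienoate by 1,2-addition to the primary allylic alcohol (hydride ester reduction).

Step 21
Reactants: 28 (7S,8S)-8-[(1E,3E)-5-hydroxy-3-methylpenta-1,3-dien-1-yl]-7,9,9-trimethyl-1,4-dioxaspiro[4.5]decan-7-ol
Product: 30 {(2E,4E)-5-[(7S,8S)-7-hydroxy-7,9,9-trimethyl-1,4-dioxaspiro[4.5]decan-8-yl]-3-methylpenta-2,4-dien-1-yl}triphenylphosphonium bromide, via allylic bromide 29 (not isolated)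
Conditions: CBr4 (1.2 equiv), PPh3 (1.2 equiv), CH2Cl2, −20 → 0 °C; then PPh3 (1.5 equiv), rt; precipitate with Et2O
Reagents that add atoms: carbon tetrabromide BrC(Br)(Br)Br; triphenylphosphine c1ccccc1P(c1ccccc1)c1ccccc1
Why: Appel bromination of the primary allylic alcohol followed by SN2 quaternisation with PPh3 gives the Wittig salt under neutral conditions.

**Assembly**

Step 22
Reactants: 19 {(2E,4E)-5-[(7R,8S)-7-hydroxy-7,9,9-trimethyl-1,4-dioxaspiro[4.5]decan-8-yl]-3-methylpenta-2,4-dien-1-yl}triphenylphosphonium bromide; 31 (2E,4E,6E)-2,7-dimethylocta-2,4,6-trienedial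
Product: 33 (2E,4E,6E,8E,10E,12E)-13-[(7R,8S)-7-hydroxy-7,9,9-trimethyl-1,4-dioxaspiro[4.5]decan-8-yl]-2,7,11-trimethyltrideca-2,4,6,8,10,12-hexaenal, via phosphonium ylide 32 (not isolated)
Conditions: NaOMe (1.1 equiv), MeOH/CH2Cl2, 0 °C → rt, 31 in threefold excess (recovered); then I2 (1 mol%), CH2Cl2, rt, daylight
Reagents that add atoms: none
Why: Wittig olefination of the allylic ylide with one formyl group of the symmetrical dialdehyde (excess suppresses double condensation) builds C11'=C12', and the E/Z mixture at this bond is converged to all-E by iodine-catalysed equilibration.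

Step 23
Reactants: 33 (2E,4E,6E,8E,10E,12E)-13-[(7R,8S)-7-hydroxy-7,9,9-trimethyl-1,4-dioxaspiro[4.5]decan-8-yl]-2,7,11-trimethyltrideca-2,4,6,8,10,12-hexaenal; 30 {(2E,4E)-5-[(7S,8S)-7-hydroxy-7,9,9-trimethyl-1,4-dioxaspiro[4.5]decan-8-yl]-3-methylpenta-2,4-dien-1-yl}triphenylphosphonium bromide
Product: 35 all-E (5S,6S,5'R,6'S)-3,3:3',3'-bis(ethylenedioxy)-5,6,5',6'-tetrahydro-β,β-carotene-5,5'-diol, via phosphonium ylide 34 (not isolated)
Conditions: NaOMe (1.2 equiv), MeOH/CH2Cl2, rt; then heptane, reflux, N2, dark; crystallisation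
Reagents that add atoms: none
Why: The second Wittig olefination joins the trans end group through C11=C12, and the hindered Z isomers at the new bond revert thermally to the all-E polyene, which crystallises.

Step 24
Reactants: 35 all-E (5S,6S,5'R,6'S)-3,3:3',3'-bis(ethylenedioxy)-5,6,5',6'-tetrahydro-β,β-carotene-5,5'-diol
Product: 36 all-E (5S,6S,5'R,6'S)-5,5'-dihydroxy-5,6,5',6'-tetrahydro-β,β-carotene-3,3'-dione (CNP0366900.1)
Conditions: 10% aq. oxalic acid on SiO2, CH2Cl2, rt, N2, dark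
Reagents that add atoms: water O
Why: Acid-catalysed ketal hydrolysis on wet oxalic-acid-loaded silica is mild enough to leave the tertiary β-hydroxy ketones undehydrated and the polyene intact, and no stereocentre is involved.

**Compound list**
1 | ethyl acetoacetate | CCOC(=O)CC(C)=O | starting material
2 | mesityl oxide (4-methylpent-3-en-2-one) | CC(=O)C=C(C)C | starting material
3 | ethyl 2-acetyl-3,3-dimethyl-5-oxohexanoate (Michael adduct, racemic) | CCOC(=O)C(C(C)=O)C(C)(C)CC(C)=O | intermediate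
4 | ethyl 2-hydroxy-2,6,6-trimethyl-4-oxocyclohexane-1-carboxylate (cyclic ketol, stereoisomer mixture) | CCOC(=O)C1C(C)(O)CC(=O)CC1(C)C | intermediate
5 | racemic ethyl 2,6,6-trimethyl-4-oxocyclohex-2-ene-1-carboxylate | CCOC(=O)C1C(C)=CC(=O)CC1(C)C | intermediate
6 | ethyl 7,9,9-trimethyl-1,4-dioxaspiro[4.5]dec-7-ene-8-carboxylate | CCOC(=O)C1=C(C)CC2(CC1(C)C)OCCO2 | intermediate
7 | (7,9,9-trimethyl-1,4-dioxaspiro[4.5]dec-7-en-8-yl)methanol | OCC1=C(C)CC2(CC1(C)C)OCCO2 | intermediate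
8 | [(1R,6R)-2,2,6-trimethylspiro[7-oxabicyclo[4.1.0]heptane-4,2'-[1,3]dioxolan]-1-yl]methanol | OC[C@]12O[C@]2(C)CC2(OCCO2)CC1(C)C | intermediate
9 | (1S,6R)-2,2,6-trimethylspiro[7-oxabicyclo[4.1.0]heptane-4,2'-[1,3]dioxolane]-1-carbaldehyde | O=C[C@]12O[C@]2(C)CC2(OCCO2)CC1(C)C | intermediate
10 | methyl (triphenylphosphoranylidene)acetate | COC(=O)C=P(c1ccccc1)(c1ccccc1)c1ccccc1 | starting material
11 | methyl (2E)-3-[(1S,6R)-2,2,6-trimethylspiro[7-oxabicyclo[4.1.0]heptane-4,2'-[1,3]dioxolan]-1-yl]prop-2-enoate | COC(=O)/C=C/[C@]12O[C@]2(C)CC2(OCCO2)CC1(C)C | intermediate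
12 | methyl (2E)-3-[(7R,8S)-7-hydroxy-7,9,9-trimethyl-1,4-dioxaspiro[4.5]decan-8-yl]prop-2-enoate | COC(=O)/C=C/[C@H]1C(C)(C)CC2(OCCO2)C[C@@]1(C)O | intermediate
13 | (2E)-3-[(7R,8S)-7-hydroxy-7,9,9-trimethyl-1,4-dioxaspiro[4.5]decan-8-yl]-N-methoxy-N-methylprop-2-enamide | CON(C)C(=O)/C=C/[C@H]1C(C)(C)CC2(OCCO2)C[C@@]1(C)O | intermediate
14 | (3E)-4-[(7R,8S)-7-hydroxy-7,9,9-trimethyl-1,4-dioxaspiro[4.5]decan-8-yl]but-3-en-2-one | CC(=O)/C=C/[C@H]1C(C)(C)CC2(OCCO2)C[C@@]1(C)O | intermediate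
15 | triethyl phosphonoacetate | CCOC(=O)CP(=O)(OCC)OCC | starting material
16 | ethyl (2E,4E)-5-[(7R,8S)-7-hydroxy-7,9,9-trimethyl-1,4-dioxaspiro[4.5]decan-8-yl]-3-methylpenta-2,4-dienoate | CCOC(=O)/C=C(C)/C=C/[C@H]1C(C)(C)CC2(OCCO2)C[C@@]1(C)O | intermediate
17 | (7R,8S)-8-[(1E,3E)-5-hydroxy-3-methylpenta-1,3-dien-1-yl]-7,9,9-trimethyl-1,4-dioxaspiro[4.5]decan-7-ol | OC/C=C(C)/C=C/[C@H]1C(C)(C)CC2(OCCO2)C[C@@]1(C)O | intermediate
18 | (7R,8S)-8-[(1E,3E)-5-bromo-3-methylpenta-1,3-dien-1-yl]-7,9,9-trimethyl-1,4-dioxaspiro[4.5]decan-7-ol | BrC/C=C(C)/C=C/[C@H]1C(C)(C)CC2(OCCO2)C[C@@]1(C)O | intermediate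
19 | {(2E,4E)-5-[(7R,8S)-7-hydroxy-7,9,9-trimethyl-1,4-dioxaspiro[4.5]decan-8-yl]-3-methylpenta-2,4-dien-1-yl}triphenylphosphonium bromide | [Br-].c1ccccc1[P+](c1ccccc1)(c1ccccc1)C/C=C(C)/C=C/[C@H]1C(C)(C)CC2(OCCO2)C[C@@]1(C)O | intermediate
20 | [(1S,6S)-2,2,6-trimethylspiro[7-oxabicyclo[4.1.0]heptane-4,2'-[1,3]dioxolan]-1-yl]methanol | OC[C@@]12O[C@@]2(C)CC2(OCCO2)CC1(C)C | intermediate
21 | (1R,6S)-2,2,6-trimethylspiro[7-oxabicyclo[4.1.0]heptane-4,2'-[1,3]dioxolane]-1-carbaldehyde | O=C[C@@]12O[C@@]2(C)CC2(OCCO2)CC1(C)C | intermediate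
22 | methyl 2-[bis(2,2,2-trifluoroethoxy)phosphoryl]acetate | COC(=O)CP(=O)(OCC(F)(F)F)OCC(F)(F)F | starting material
23 | methyl (2Z)-3-[(1R,6S)-2,2,6-trimethylspiro[7-oxabicyclo[4.1.0]heptane-4,2'-[1,3]dioxolan]-1-yl]prop-2-enoate | COC(=O)/C=C\[C@@]12O[C@@]2(C)CC2(OCCO2)CC1(C)C | intermediate
24 | methyl (2E)-3-[(7S,8S)-7-hydroxy-7,9,9-trimethyl-1,4-dioxaspiro[4.5]decan-8-yl]prop-2-enoate | COC(=O)/C=C/[C@H]1C(C)(C)CC2(OCCO2)C[C@]1(C)O | intermediate
25 | (2E)-3-[(7S,8S)-7-hydroxy-7,9,9-trimethyl-1,4-dioxaspiro[4.5]decan-8-yl]-N-methoxy-N-methylprop-2-enamide | CON(C)C(=O)/C=C/[C@H]1C(C)(C)CC2(OCCO2)C[C@]1(C)O | intermediate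
26 | (3E)-4-[(7S,8S)-7-hydroxy-7,9,9-trimethyl-1,4-dioxaspiro[4.5]decan-8-yl]but-3-en-2-one | CC(=O)/C=C/[C@H]1C(C)(C)CC2(OCCO2)C[C@]1(C)O | intermediate
27 | ethyl (2E,4E)-5-[(7S,8S)-7-hydroxy-7,9,9-trimethyl-1,4-dioxaspiro[4.5]decan-8-yl]-3-methylpenta-2,4-dienoate | CCOC(=O)/C=C(C)/C=C/[C@H]1C(C)(C)CC2(OCCO2)C[C@]1(C)O | intermediate
28 | (7S,8S)-8-[(1E,3E)-5-hydroxy-3-methylpenta-1,3-dien-1-yl]-7,9,9-trimethyl-1,4-dioxaspiro[4.5]decan-7-ol | OC/C=C(C)/C=C/[C@H]1C(C)(C)CC2(OCCO2)C[C@]1(C)O | intermediate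
29 | (7S,8S)-8-[(1E,3E)-5-bromo-3-methylpenta-1,3-dien-1-yl]-7,9,9-trimethyl-1,4-dioxaspiro[4.5]decan-7-ol | BrC/C=C(C)/C=C/[C@H]1C(C)(C)CC2(OCCO2)C[C@]1(C)O | intermediate
30 | {(2E,4E)-5-[(7S,8S)-7-hydroxy-7,9,9-trimethyl-1,4-dioxaspiro[4.5]decan-8-yl]-3-methylpenta-2,4-dien-1-yl}triphenylphosphonium bromide | [Br-].c1ccccc1[P+](c1ccccc1)(c1ccccc1)C/C=C(C)/C=C/[C@H]1C(C)(C)CC2(OCCO2)C[C@]1(C)O | intermediate
31 | (2E,4E,6E)-2,7-dimethylocta-2,4,6-trienedial | O=C/C(C)=C/C=C/C=C(C)/C=O | starting material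
32 | {(2E,4E)-5-[(7R,8S)-7-hydroxy-7,9,9-trimethyl-1,4-dioxaspiro[4.5]decan-8-yl]-3-methylpenta-2,4-dien-1-ylidene}triphenylphosphorane | c1ccccc1P(c1ccccc1)(c1ccccc1)=C/C=C(C)/C=C/[C@H]1C(C)(C)CC2(OCCO2)C[C@@]1(C)O | intermediate
33 | (2E,4E,6E,8E,10E,12E)-13-[(7R,8S)-7-hydroxy-7,9,9-trimethyl-1,4-dioxaspiro[4.5]decan-8-yl]-2,7,11-trimethyltrideca-2,4,6,8,10,12-hexaenal | O=C/C(C)=C/C=C/C=C(C)/C=C/C=C(C)/C=C/[C@H]1C(C)(C)CC2(OCCO2)C[C@@]1(C)O | intermediate
34 | {(2E,4E)-5-[(7S,8S)-7-hydroxy-7,9,9-trimethyl-1,4-dioxaspiro[4.5]decan-8-yl]-3-methylpenta-2,4-dien-1-ylidene}triphenylphosphorane | c1ccccc1P(c1ccccc1)(c1ccccc1)=C/C=C(C)/C=C/[C@H]1C(C)(C)CC2(OCCO2)C[C@]1(C)O | intermediate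
35 | all-E (5S,6S,5'R,6'S)-3,3:3',3'-bis(ethylenedioxy)-5,6,5',6'-tetrahydro-β,β-carotene-5,5'-diol | CC(/C=C/C=C(C)/C=C/[C@H]1C(C)(C)CC2(OCCO2)C[C@]1(C)O)=C\C=C\C=C(C)\C=C\C=C(C)\C=C\[C@H]1C(C)(C)CC2(OCCO2)C[C@@]1(C)O | intermediate
36 | all-E (5S,6S,5'R,6'S)-5,5'-dihydroxy-5,6,5',6'-tetrahydro-β,β-carotene-3,3'-dione | CC(/C=C/C=C(C)/C=C/[C@H]1C(C)(C)CC(=O)C[C@]1(C)O)=C\C=C\C=C(C)\C=C\C=C(C)\C=C\[C@H]1C(C)(C)CC(=O)C[C@@]1(C)O | target

**Totals**
Total steps: 24. Longest linear sequence: 15 steps (1–12, then 22–24).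

**Three steps most likely to fail, with fallbacks**

Step 16 (retentive hydrogenolysis of the Z-enoate). If hydride transfer outruns the anti-to-syn isomerisation, the cis epimer contaminates 24. The fallback sets out from 23 and returns at 24. Reduce 23 with SmI2 (THF/MeOH, −78 °C), which cleaves the C6–O bond through the ester radical anion and gives the deconjugated methyl 3-[(7S)-7-hydroxy-7,9,9-trimethyl-1,4-dioxaspiro[4.5]decan-8-ylidene]propanoate F1. Hydrogenate it with [Ir(cod)(PCy3)(py)]PF6 under H2 in CH2Cl2; the tertiary hydroxyl directs H2 to its own face, so C6–H ends syn to OH, giving methyl 3-[(7S,8S)-7-hydroxy-7,9,9-trimethyl-1,4-dioxaspiro[4.5]decan-8-yl]propanoate F2. Selenenylate α to the ester (LDA 2.2 equiv, PhSeBr, THF, −78 °C) to methyl 3-[(7S,8S)-7-hydroxy-7,9,9-trimethyl-1,4-dioxaspiro[4.5]decan-8-yl]-2-(phenylselanyl)propanoate F3, then oxidise with H2O2; selenoxide syn-elimination gives the E-enoate 24.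

Step 7 (hydride delivery with inversion to the hindered C6 next to an acrylate). The fallback sets out from 9 and returns at 12. Methylenate 9 with Ph3P=CH2 (THF, 0 °C) to (1S,6R)-1-ethenyl-2,2,6-trimethylspiro[7-oxabicyclo[4.1.0]heptane-4,2'-[1,3]dioxolane] F4. Run the same Pd2(dba)3·CHCl3/n-Bu3P/HCO2H/Et3N hydrogenolysis on this terminal alkenyl oxirane (hydride to the more substituted allyl terminus with inversion) to give (7R,8S)-8-ethenyl-7,9,9-trimethyl-1,4-dioxaspiro[4.5]decan-7-ol F5. Cross-metathesis with methyl acrylate (second-generation Hoveyda–Grubbs catalyst, RuCl2(H2IMes)(=CH–C6H4-2-OiPr), CH2Cl2, 40 °C) then installs the E-enoate and gives 12.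

Step 24 (double ketal hydrolysis on the polyene without dehydrating the β-hydroxy ketones). The fallback unmasks the ketones one stage earlier; it sets out from 33 and 30 and returns at 36. Wet oxalic acid on SiO2 converts 33 into (2E,4E,6E,8E,10E,12E)-13-[(1S,2R)-2-hydroxy-2,6,6-trimethyl-4-oxocyclohexyl]-2,7,11-trimethyltrideca-2,4,6,8,10,12-hexaenal F6, and converts 30 into {(2E,4E)-5-[(1S,2S)-2-hydroxy-2,6,6-trimethyl-4-oxocyclohexyl]-3-methylpenta-2,4-dien-1-yl}triphenylphosphonium bromide F7. The two are joined by a base-free Wittig reaction (1,2-epoxybutane, EtOH, 70 °C, then thermal equilibration to all-E), which gives 36 directly.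

**Further compounds**
F1 | step 16 | methyl 3-[(7S)-7-hydroxy-7,9,9-trimethyl-1,4-dioxaspiro[4.5]decan-8-ylidene]propanoate (E/Z mixture at the exocyclic alkene) | COC(=O)CC=C1C(C)(C)CC2(OCCO2)C[C@]1(C)O
F2 | step 16 | methyl 3-[(7S,8S)-7-hydroxy-7,9,9-trimethyl-1,4-dioxaspiro[4.5]decan-8-yl]propanoate | COC(=O)CC[C@H]1C(C)(C)CC2(OCCO2)C[C@]1(C)O
F3 | step 16 | methyl 3-[(7S,8S)-7-hydroxy-7,9,9-trimethyl-1,4-dioxaspiro[4.5]decan-8-yl]-2-(phenylselanyl)propanoate (both C2 epimers) | COC(=O)C([Se]c1ccccc1)C[C@H]1C(C)(C)CC2(OCCO2)C[C@]1(C)O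
F4 | step 7 | (1S,6R)-1-ethenyl-2,2,6-trimethylspiro[7-oxabicyclo[4.1.0]heptane-4,2'-[1,3]dioxolane] | C=C[C@]12O[C@]2(C)CC2(OCCO2)CC1(C)C
F5 | step 7 | (7R,8S)-8-ethenyl-7,9,9-trimethyl-1,4-dioxaspiro[4.5]decan-7-ol | C=C[C@H]1C(C)(C)CC2(OCCO2)C[C@@]1(C)O
F6 | step 24 | (2E,4E,6E,8E,10E,12E)-13-[(1S,2R)-2-hydroxy-2,6,6-trimethyl-4-oxocyclohexyl]-2,7,11-trimethyltrideca-2,4,6,8,10,12-hexaenal | O=C/C(C)=C/C=C/C=C(C)/C=C/C=C(C)/C=C/[C@H]1C(C)(C)CC(=O)C[C@@]1(C)O
F7 | step 24 | {(2E,4E)-5-[(1S,2S)-2-hydroxy-2,6,6-trimethyl-4-oxocyclohexyl]-3-methylpenta-2,4-dien-1-yl}triphenylphosphonium bromide | [Br-].c1ccccc1[P+](c1ccccc1)(c1ccccc1)C/C=C(C)/C=C/[C@H]1C(C)(C)CC(=O)C[C@]1(C)O
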